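## Retrosynthetic overview

- The target is cut at three places: the Ar–C1' bond with the C2'=C3' alkene (alkyne carboalumination, then Pd benzyl coupling), the C4'–C5' bond (catalytic asymmetric propargylation of a geranial-type enal), and the oxolane ring bond C12'–C13'.
- The arene is bought, so the oxolane (O, C15', C14', C13', C12') is the only ring formed. It is closed early, on a geraniol-derived C10 fragment, by joining C13' (an aldehyde carbon, used as its tosylhydrazone) to C12' (a C–H carbon) in a cobalt-catalysed radical 1,5-C–H alkylation.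
- Enabling feature: the C12'–H bond is both allylic to the C10'=C11' alkene and α to the ether oxygen that becomes the ring oxygen, and it lies 1,5 to C13'. It is therefore the weakest C–H bond within reach of a C13' radical.
- Stereocentres: C14' comes from methyl (S)-glycerate acetonide; C12' is set in the key step (catalyst control, reinforced by C14'); C5' is set by chiral phosphoric acid-catalysed allenylboration.
- The three E-alkenes come from geraniol (C6'=C7'), SeO2 oxidation of its E-methyl group (C10'=C11') and syn-carboalumination (C2'=C3'); acetylation and global desilylation finish the route.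

Key step: step 10

Remark: side-chain carbons are numbered C1' (benzylic CH2) to C15' (CMe2 of the oxolane). The sense of induction of the two chiral catalysts (steps 10 and 13) is taken by analogy with simpler substrates, and the antipode of each catalyst is chosen accordingly.

## Route

Step 1
Reactants: 1 geraniol
Product: 2 geranyl 4-methoxybenzyl ether, 1-({[(2E)-3,7-dimethylocta-2,6-dien-1-yl]oxy}methyl)-4-methoxybenzene
Conditions: NaH, 4-methoxybenzyl chloride, Bu4NI (cat.), THF/DMF, 0 °C to rt
Reagents that add atoms: 4-methoxybenzyl chloride, COc1ccc(CCl)cc1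
Why: Williamson etherification of the primary allylic alkoxide gives a PMB ether that survives base, mild acid and the radical step and is removed oxidatively in step 11.

Step 2
Reactants: 2 geranyl 4-methoxybenzyl ether
Product: 3 (2E,6E)-8-[(4-methoxyphenyl)methoxy]-2,6-dimethylocta-2,6-dien-1-ol
Conditions: SeO2 (cat.), t-BuOOH, salicylic acid (cat.), CH2Cl2, 0 °C to rt
Reagents that add atoms: tert-butyl hydroperoxide (oxygen source, relayed by SeO2), CC(C)(C)OO
Why: The SeO2-catalysed allylic oxidation (ene reaction, then [2,3]-sigmatropic shift) should attack the E-methyl group of the terminal, most electron-rich alkene and give the E-allylic alcohol, the C6'=C7' alkene being deactivated by its allylic ether oxygen.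

Step 3
Reactants: 3 (2E,6E)-8-[(4-methoxyphenyl)methoxy]-2,6-dimethylocta-2,6-dien-1-ol
Product: 4 1-({[(2E,6E)-8-bromo-3,7-dimethylocta-2,6-dien-1-yl]oxy}methyl)-4-methoxybenzene
Conditions: CBr4, PPh3, CH2Cl2, 0 °C
Reagents that add atoms: carbon tetrabromide, BrC(Br)(Br)Br
Why: Appel bromination displaces the oxyphosphonium group of the primary allylic alcohol by SN2 without allylic transposition or loss of E geometry.

Step 4
Reactants: 5 methyl (4S)-2,2-dimethyl-1,3-dioxolane-4-carboxylate
Product: 6 2-[(4S)-2,2-dimethyl-1,3-dioxolan-4-yl]propan-2-ol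
Conditions: MeMgBr (3 equiv), THF, 0 °C to rt; aq. NH4Cl
Reagents that add atoms: methylmagnesium bromide, C[Mg]Br
Why: Double Grignard addition to the ester builds the CMe2 carbinol (C15') without touching the chiral-pool stereocentre that becomes C14'.

Step 5
Reactants: 4 1-({[(2E,6E)-8-bromo-3,7-dimethylocta-2,6-dien-1-yl]oxy}methyl)-4-methoxybenzene; 6 2-[(4S)-2,2-dimethyl-1,3-dioxolan-4-yl]propan-2-ol
Product: 7 (4S)-4-[2-({(2E,6E)-8-[(4-methoxyphenyl)methoxy]-2,6-dimethylocta-2,6-dien-1-yl}oxy)propan-2-yl]-2,2-dimethyl-1,3-dioxolane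
Conditions: NaH, Bu4NI (cat.), THF/DMF, 0 °C to 40 °C
Reagents that add atoms: none
Why: Williamson etherification of the tertiary sodium alkoxide with the unhindered primary allylic bromide (SN2) forms the C15'–O–C12' ether while the acetonide masks the other two hydroxyl groups.

Step 6
Reactants: 7 (4S)-4-[2-({(2E,6E)-8-[(4-methoxyphenyl)methoxy]-2,6-dimethylocta-2,6-dien-1-yl}oxy)propan-2-yl]-2,2-dimethyl-1,3-dioxolane
Product: 8 (2S)-3-({(2E,6E)-8-[(4-methoxyphenyl)methoxy]-2,6-dimethylocta-2,6-dien-1-yl}oxy)-3-methylbutane-1,2-diol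
Conditions: AcOH/H2O/THF (3:1:1), 45 °C
Reagents that add atoms: none
Why: Mild acid hydrolysis of the terminal acetonide should leave the PMB ether, the allylic ether and the trisubstituted alkenes untouched.

Step 7
Reactants: 8 (2S)-3-({(2E,6E)-8-[(4-methoxyphenyl)methoxy]-2,6-dimethylocta-2,6-dien-1-yl}oxy)-3-methylbutane-1,2-diol
Product: 9 {[(2S)-3-({(2E,6E)-8-[(4-methoxyphenyl)methoxy]-2,6-dimethylocta-2,6-dien-1-yl}oxy)-3-methylbutane-1,2-diyl]bis(oxy)}bis(triethylsilane)
Conditions: TESOTf (2.5 equiv), 2,6-lutidine, CH2Cl2, −78 °C to 0 °C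
Reagents that add atoms: triethylsilyl trifluoromethanesulfonate, CC[Si](CC)(CC)OS(=O)(=O)C(F)(F)F
Why: The silyl triflate silylates both the primary hydroxyl and the hindered secondary hydroxyl next to the quaternary carbon.

Step 8
Reactants: 9 {[(2S)-3-({(2E,6E)-8-[(4-methoxyphenyl)methoxy]-2,6-dimethylocta-2,6-dien-1-yl}oxy)-3-methylbutane-1,2-diyl]bis(oxy)}bis(triethylsilane)
Product: 10 (2R)-3-({(2E,6E)-8-[(4-methoxyphenyl)methoxy]-2,6-dimethylocta-2,6-dien-1-yl}oxy)-3-methyl-2-[(triethylsilyl)oxy]butanal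
Conditions: (COCl)2, DMSO, CH2Cl2, −78 °C to −40 °C; then Et3N, −78 °C to rt
Reagents that add atoms: none
Why: Under Swern conditions a primary triethylsilyl ether is cleaved and oxidised directly to the aldehyde while the secondary one stays, and the cold, briefly basic conditions should not epimerise the α-silyloxy centre (the descriptor changes to R only because CHO outranks CMe2).

Step 9
Reactants: 10 (2R)-3-({(2E,6E)-8-[(4-methoxyphenyl)methoxy]-2,6-dimethylocta-2,6-dien-1-yl}oxy)-3-methyl-2-[(triethylsilyl)oxy]butanal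
Product: 11 N'-[(2S)-3-({(2E,6E)-8-[(4-methoxyphenyl)methoxy]-2,6-dimethylocta-2,6-dien-1-yl}oxy)-3-methyl-2-[(triethylsilyl)oxy]butylidene]-4-methylbenzenesulfonohydrazide
Conditions: TsNHNH2 (1.05 equiv), MeOH, rt
Reagents that add atoms: 4-methylbenzenesulfonohydrazide, Cc1ccc(cc1)S(=O)(=O)NN
Why: Neutral condensation of the aldehyde with tosylhydrazide gives the bench-stable diazo precursor without enolisation of the α-stereocentre.

Step 10
Reactants: 11 N'-[(2S)-3-({(2E,6E)-8-[(4-methoxyphenyl)methoxy]-2,6-dimethylocta-2,6-dien-1-yl}oxy)-3-methyl-2-[(triethylsilyl)oxy]butylidene]-4-methylbenzenesulfonohydrazide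
Product: 13 triethyl({(3S,5S)-5-[(2E,6E)-8-[(4-methoxyphenyl)methoxy]-6-methylocta-2,6-dien-2-yl]-2,2-dimethyloxolan-3-yl}oxy)silane, via diazoalkane 12 (not isolated)
Conditions: chiral amidoporphyrin complex of divalent cobalt, for example [Co(2,6-DiMeO-Hu(C6)Phyrin)] (2–5 mol %), Cs2CO3 (2 equiv), 1,4-dioxane, 40–60 °C, N2
Reagents that add atoms: none
Why: Cs2CO3 converts hydrazone 11 into diazoalkane 12 (Bamford–Stevens), which the divalent cobalt metalloradical turns, with loss of N2, into a cobalt-bound alkyl radical at C13'; this radical abstracts the C12' hydrogen through a six-membered transition state (1,5-hydrogen atom transfer), and the resulting allylic, α-alkoxy radical attacks C13' in a homolytic substitution that forms the C12'–C13' bond and returns the catalyst. The closest known reaction type is the cobalt-porphyrin-catalysed enantioselective radical 1,5-C–H alkylation of aldehyde-derived tosylhydrazones at benzylic, allylic and propargylic C–H bonds next to nitrogen or oxygen, which gives 2-substituted pyrrolidines and oxolanes. The oxolane is thus closed in a formal 1,5-C–H insertion, a 5-membered ring closure by intramolecular radical substitution (3-exo-tet at the cobalt-bound carbon). The new stereocentre C12' is set in this substitution inside the chiral cavity of the porphyrin (catalyst control, the ligand antipode being chosen for 12'S) and should be reinforced by the resident C14' silyloxy group, which sits pseudo-equatorial in the envelope-like transition state so that the 12',14'-cis oxolane is the matched product. The step needs hydrogen abstraction to outrun 1,2-hydrogen shift from C14' and cyclopropanation of the C10'=C11' alkene, and it needs closure at the oxygen-bearing end of the allyl radical with the E geometry kept. The weak, doubly activated C12'–H bond, the geminal methyl groups on C15' that fold the chain, the stepwise radical character of the cobalt carbene and the fast 5-membered closure (against a 7-membered one at C10') should secure this.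

Step 11
Reactants: 13 triethyl({(3S,5S)-5-[(2E,6E)-8-[(4-methoxyphenyl)methoxy]-6-methylocta-2,6-dien-2-yl]-2,2-dimethyloxolan-3-yl}oxy)silane
Product: 14 (2E,6E)-7-{(2S,4S)-5,5-dimethyl-4-[(triethylsilyl)oxy]oxolan-2-yl}-3-methylocta-2,6-dien-1-ol
Conditions: DDQ (1.3 equiv), CH2Cl2/pH 7 phosphate buffer (10:1), 0 °C
Reagents that add atoms: none
Why: DDQ abstracts hydride from the electron-rich PMB ether far faster than from the allylic oxolane C–H or the alkenes, and the buffered water hydrolyses the oxocarbenium ion to the free allylic alcohol.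

Step 12
Reactants: 14 (2E,6E)-7-{(2S,4S)-5,5-dimethyl-4-[(triethylsilyl)oxy]oxolan-2-yl}-3-methylocta-2,6-dien-1-ol
Product: 15 (2E,6E)-7-{(2S,4S)-5,5-dimethyl-4-[(triethylsilyl)oxy]oxolan-2-yl}-3-methylocta-2,6-dienal
Conditions: PhI(OAc)2 (1.2 equiv), TEMPO (10 mol %), CH2Cl2, rt
Reagents that add atoms: none
Why: The oxoammonium-mediated oxidation takes the primary allylic alcohol to the enal without E/Z isomerisation or over-oxidation.

Step 13
Reactants: 15 (2E,6E)-7-{(2S,4S)-5,5-dimethyl-4-[(triethylsilyl)oxy]oxolan-2-yl}-3-methylocta-2,6-dienal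
Product: 17 (4R,5E,9E)-10-{(2S,4S)-5,5-dimethyl-4-[(triethylsilyl)oxy]oxolan-2-yl}-6-methylundeca-5,9-dien-1-yn-4-ol, via pinacol borate ester 16 (not isolated)
Conditions: allenylboronic acid pinacol ester (1.5 equiv), (R)-3,3'-bis(2,4,6-triisopropylphenyl)-1,1'-binaphthyl-2,2'-diyl hydrogen phosphate (10 mol %), 4 Å molecular sieves, toluene, −20 °C; aq. NaHCO3 work-up
Reagents that add atoms: allenylboronic acid pinacol ester, C=C=CB1OC(C)(C)C(C)(C)O1
Why: Chiral phosphoric acid-catalysed allenylboration (SE2' transfer through a closed six-membered transition state held by the acid) should deliver the propargyl group to the Re face of the enal and set C5' as R under catalyst control, the remote oxolane centres having no influence.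

Step 14
Reactants: 18 4-methoxy-2-methylphenol
Product: 19 2-hydroxy-5-methoxy-3-methylbenzaldehyde
Conditions: MgCl2, Et3N, paraformaldehyde, MeCN, reflux; aq. HCl work-up
Reagents that add atoms: paraformaldehyde (as formaldehyde), C=O
Why: In the magnesium-mediated ortho-formylation (Casnati–Skattebøl) the magnesium phenoxide directs formaldehyde to the only free ortho position and a second formaldehyde accepts hydride to give the aldehyde.

Step 15
Reactants: 19 2-hydroxy-5-methoxy-3-methylbenzaldehyde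
Product: 20 2-[(tert-butyldimethylsilyl)oxy]-5-methoxy-3-methylbenzaldehyde
Conditions: TBSCl, imidazole, DMF, rt
Reagents that add atoms: tert-butyldimethylsilyl chloride, CC(C)(C)[Si](C)(C)Cl
Why: Silylation masks the phenol with a group that tolerates the organoaluminium coupling and is removed by fluoride without touching an acetate.

Step 16
Reactants: 20 2-[(tert-butyldimethylsilyl)oxy]-5-methoxy-3-methylbenzaldehyde
Product: 21 {2-[(tert-butyldimethylsilyl)oxy]-5-methoxy-3-methylphenyl}methanol
Conditions: NaBH4, MeOH/THF, 0 °C, short reaction time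
Reagents that add atoms: none
Why: Borohydride reduction of the aldehyde at 0 °C should be faster than migration of the silyl group from the phenol oxygen to the new benzylic alkoxide.

Step 17
Reactants: 21 {2-[(tert-butyldimethylsilyl)oxy]-5-methoxy-3-methylphenyl}methanol
Product: 22 tert-butyl[2-(chloromethyl)-4-methoxy-6-methylphenoxy]dimethylsilane
Conditions: PPh3, N-chlorosuccinimide, THF, 0 °C to rt
Reagents that add atoms: N-chlorosuccinimide, O=C1CCC(=O)N1Cl
Why: Appel-type chlorination under neutral conditions gives the benzylic chloride without cleaving the aryl silyl ether.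

Step 18
Reactants: 17 (4R,5E,9E)-10-{(2S,4S)-5,5-dimethyl-4-[(triethylsilyl)oxy]oxolan-2-yl}-6-methylundeca-5,9-dien-1-yn-4-ol; 22 tert-butyl[2-(chloromethyl)-4-methoxy-6-methylphenoxy]dimethylsilane
Product: 24 (2E,5R,6E,10E)-1-{2-[(tert-butyldimethylsilyl)oxy]-5-methoxy-3-methylphenyl}-11-{(2S,4S)-5,5-dimethyl-4-[(triethylsilyl)oxy]oxolan-2-yl}-3,7-dimethyldodeca-2,6,10-trien-5-ol, via alkenylalane 23 (not isolated)
Conditions: Me3Al (3.5 equiv), Cp2ZrCl2 (0.3 equiv), CH2Cl2, 0 °C to rt; volatiles removed; then 22, Pd(PPh3)4 (5 mol %), THF, rt; aq. Rochelle salt work-up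
Reagents that add atoms: trimethylaluminium, C[Al](C)C
Why: Negishi zirconium-catalysed syn-carboalumination of the terminal alkyne (methyl to the internal carbon, aluminium to the terminus, the hydroxyl masked in situ as its aluminium alkoxide) gives only the E-alkenylalane, which zerovalent palladium couples with the benzylic chloride with retention of alkene geometry.

Step 19
Reactants: 24 (2E,5R,6E,10E)-1-{2-[(tert-butyldimethylsilyl)oxy]-5-methoxy-3-methylphenyl}-11-{(2S,4S)-5,5-dimethyl-4-[(triethylsilyl)oxy]oxolan-2-yl}-3,7-dimethyldodeca-2,6,10-trien-5-ol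
Product: 25 (2E,5R,6E,10E)-1-{2-[(tert-butyldimethylsilyl)oxy]-5-methoxy-3-methylphenyl}-11-{(2S,4S)-5,5-dimethyl-4-[(triethylsilyl)oxy]oxolan-2-yl}-3,7-dimethyldodeca-2,6,10-trien-5-yl acetate
Conditions: Ac2O, pyridine, DMAP (cat.), CH2Cl2, 0 °C to rt
Reagents that add atoms: acetic anhydride, CC(=O)OC(C)=O
Why: The only free hydroxyl, at C5', is acylated under nucleophilic catalysis with no risk to the stereocentre.

Step 20
Reactants: 25 (2E,5R,6E,10E)-1-{2-[(tert-butyldimethylsilyl)oxy]-5-methoxy-3-methylphenyl}-11-{(2S,4S)-5,5-dimethyl-4-[(triethylsilyl)oxy]oxolan-2-yl}-3,7-dimethyldodeca-2,6,10-trien-5-yl acetate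
Product: 26 (2E,5R,6E,10E)-1-(2-hydroxy-5-methoxy-3-methylphenyl)-11-[(2S,4S)-4-hydroxy-5,5-dimethyloxolan-2-yl]-3,7-dimethyldodeca-2,6,10-trien-5-yl acetate (CNP0148147.2)
Conditions: HF·pyridine, pyridine, THF, 0 °C to rt
Reagents that add atoms: none
Why: Buffered fluoride cleaves the aryl silyl ether and the secondary triethylsilyl ether while leaving the allylic acetate neither hydrolysed nor ionised.

## Compound list

1 | geraniol | OC/C=C(\C)CCC=C(C)C | starting material
2 | geranyl 4-methoxybenzyl ether | COc1ccc(COC/C=C(\C)CCC=C(C)C)cc1 | intermediate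
3 | (2E,6E)-8-[(4-methoxyphenyl)methoxy]-2,6-dimethylocta-2,6-dien-1-ol | COc1ccc(COC/C=C(\C)CC/C=C(\C)CO)cc1 | intermediate
4 | 1-({[(2E,6E)-8-bromo-3,7-dimethylocta-2,6-dien-1-yl]oxy}methyl)-4-methoxybenzene | COc1ccc(COC/C=C(\C)CC/C=C(\C)CBr)cc1 | intermediate
5 | methyl (4S)-2,2-dimethyl-1,3-dioxolane-4-carboxylate | COC(=O)[C@@H]1COC(C)(C)O1 | starting material
6 | 2-[(4S)-2,2-dimethyl-1,3-dioxolan-4-yl]propan-2-ol | CC(C)(O)[C@@H]1COC(C)(C)O1 | intermediate
7 | (4S)-4-[2-({(2E,6E)-8-[(4-methoxyphenyl)methoxy]-2,6-dimethylocta-2,6-dien-1-yl}oxy)propan-2-yl]-2,2-dimethyl-1,3-dioxolane | COc1ccc(COC/C=C(\C)CC/C=C(\C)COC(C)(C)[C@@H]2COC(C)(C)O2)cc1 | intermediate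
8 | (2S)-3-({(2E,6E)-8-[(4-methoxyphenyl)methoxy]-2,6-dimethylocta-2,6-dien-1-yl}oxy)-3-methylbutane-1,2-diol | COc1ccc(COC/C=C(\C)CC/C=C(\C)COC(C)(C)[C@@H](O)CO)cc1 | intermediate
9 | bis(triethylsilyl) ether of 8, (2S) | COc1ccc(COC/C=C(\C)CC/C=C(\C)COC(C)(C)[C@@H](O[Si](CC)(CC)CC)CO[Si](CC)(CC)CC)cc1 | intermediate
10 | (2R)-3-({(2E,6E)-8-[(4-methoxyphenyl)methoxy]-2,6-dimethylocta-2,6-dien-1-yl}oxy)-3-methyl-2-[(triethylsilyl)oxy]butanal | COc1ccc(COC/C=C(\C)CC/C=C(\C)COC(C)(C)[C@@H](O[Si](CC)(CC)CC)C=O)cc1 | intermediate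
11 | tosylhydrazone of 10, (2S) | COc1ccc(COC/C=C(\C)CC/C=C(\C)COC(C)(C)[C@@H](O[Si](CC)(CC)CC)C=NNS(=O)(=O)c2ccc(C)cc2)cc1 | intermediate
12 | {[(2S)-1-diazo-3-({(2E,6E)-8-[(4-methoxyphenyl)methoxy]-2,6-dimethylocta-2,6-dien-1-yl}oxy)-3-methylbutan-2-yl]oxy}triethylsilane | COc1ccc(COC/C=C(\C)CC/C=C(\C)COC(C)(C)[C@@H](O[Si](CC)(CC)CC)C=[N+]=[N-])cc1 | intermediate (not isolated)
13 | triethyl({(3S,5S)-5-[(2E,6E)-8-[(4-methoxyphenyl)methoxy]-6-methylocta-2,6-dien-2-yl]-2,2-dimethyloxolan-3-yl}oxy)silane | COc1ccc(COC/C=C(\C)CC/C=C(\C)[C@@H]2C[C@H](O[Si](CC)(CC)CC)C(C)(C)O2)cc1 | intermediate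
14 | (2E,6E)-7-{(2S,4S)-5,5-dimethyl-4-[(triethylsilyl)oxy]oxolan-2-yl}-3-methylocta-2,6-dien-1-ol | OC/C=C(\C)CC/C=C(\C)[C@@H]1C[C@H](O[Si](CC)(CC)CC)C(C)(C)O1 | intermediate
15 | (2E,6E)-7-{(2S,4S)-5,5-dimethyl-4-[(triethylsilyl)oxy]oxolan-2-yl}-3-methylocta-2,6-dienal | O=C/C=C(\C)CC/C=C(\C)[C@@H]1C[C@H](O[Si](CC)(CC)CC)C(C)(C)O1 | intermediate
16 | pinacol borate ester of 17 | C#CC[C@H](/C=C(\C)CC/C=C(\C)[C@@H]1C[C@H](O[Si](CC)(CC)CC)C(C)(C)O1)OB2OC(C)(C)C(C)(C)O2 | intermediate (not isolated)
17 | (4R,5E,9E)-10-{(2S,4S)-5,5-dimethyl-4-[(triethylsilyl)oxy]oxolan-2-yl}-6-methylundeca-5,9-dien-1-yn-4-ol | C#CC[C@H](/C=C(\C)CC/C=C(\C)[C@@H]1C[C@H](O[Si](CC)(CC)CC)C(C)(C)O1)O | intermediate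
18 | 4-methoxy-2-methylphenol | COc1ccc(O)c(C)c1 | starting material
19 | 2-hydroxy-5-methoxy-3-methylbenzaldehyde | COc1cc(C)c(O)c(C=O)c1 | intermediate
20 | 2-[(tert-butyldimethylsilyl)oxy]-5-methoxy-3-methylbenzaldehyde | COc1cc(C)c(O[Si](C)(C)C(C)(C)C)c(C=O)c1 | intermediate
21 | {2-[(tert-butyldimethylsilyl)oxy]-5-methoxy-3-methylphenyl}methanol | COc1cc(C)c(O[Si](C)(C)C(C)(C)C)c(CO)c1 | intermediate
22 | tert-butyl[2-(chloromethyl)-4-methoxy-6-methylphenoxy]dimethylsilane | COc1cc(C)c(O[Si](C)(C)C(C)(C)C)c(CCl)c1 | intermediate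
23 | (E)-alkenyl(dimethyl)alane of 17, as its dimethylaluminium alkoxide | C[Al](C)/C=C(\C)C[C@H](/C=C(\C)CC/C=C(\C)[C@@H]1C[C@H](O[Si](CC)(CC)CC)C(C)(C)O1)O[Al](C)C | intermediate (not isolated)
24 | (2E,5R,6E,10E)-1-{2-[(tert-butyldimethylsilyl)oxy]-5-methoxy-3-methylphenyl}-11-{(2S,4S)-5,5-dimethyl-4-[(triethylsilyl)oxy]oxolan-2-yl}-3,7-dimethyldodeca-2,6,10-trien-5-ol | COc1cc(C)c(O[Si](C)(C)C(C)(C)C)c(C/C=C(\C)C[C@H](/C=C(\C)CC/C=C(\C)[C@@H]2C[C@H](O[Si](CC)(CC)CC)C(C)(C)O2)O)c1 | intermediate
25 | acetate of 24 | COc1cc(C)c(O[Si](C)(C)C(C)(C)C)c(C/C=C(\C)C[C@H](/C=C(\C)CC/C=C(\C)[C@@H]2C[C@H](O[Si](CC)(CC)CC)C(C)(C)O2)OC(C)=O)c1 | intermediate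
26 | (2E,5R,6E,10E)-1-(2-hydroxy-5-methoxy-3-methylphenyl)-11-[(2S,4S)-4-hydroxy-5,5-dimethyloxolan-2-yl]-3,7-dimethyldodeca-2,6,10-trien-5-yl acetate | COc1cc(C)c(O)c(C/C=C(\C)C[C@H](/C=C(\C)CC/C=C(\C)[C@@H]2C[C@H](O)C(C)(C)O2)OC(C)=O)c1 | target

## Step count and risks

Total steps: 20. Longest linear sequence: 15 steps (geraniol to 26: steps 1–3, 5–13, 18–20).

**Step 10 (key step).** The cobalt carbene radical may be diverted before it abstracts the C12' hydrogen: by 1,2-hydrogen shift from C14' to a silyl enol ether, by cyclopropanation of the C10'=C11' alkene or by carbene dimerisation. Catalyst and substrate bias may also be mismatched, giving poor facial selectivity at C12'. The fallback keeps the same ring-closing bond but forms it by an ionic rearrangement; it sets out from alcohol 3 and comes back to the route at 13. Oxidation of 3 (PhI(OAc)2, TEMPO) gives (2E,6E)-8-[(4-methoxyphenyl)methoxy]-2,6-dimethylocta-2,6-dienal F1. Acid-catalysed condensation with 2-hydroxyisobutyric acid (TsOH, benzene, water removal) gives the 2-alkenyl-5,5-dimethyl-1,3-dioxolan-4-one F2. Cp2TiMe2 (toluene, 65 °C) methylenates the lactone carbonyl to the 4-methylidene-1,3-dioxolane F3. i-Bu3Al (CH2Cl2, −78 °C to 0 °C) should then trigger the Petasis–Ferrier-type rearrangement (ionisation to an allyl-stabilised oxocarbenium ion and an aluminium enolate, C12'–C13' closure) and reduce the oxolan-3-one in the same flask anti to the C12' substituent, giving the racemic cis-oxolan-3-ol F4. Lipase-catalysed acylative kinetic resolution (Candida antarctica lipase B, vinyl acetate) is expected to acetylate the (3R,5R)-enantiomer and leave the (3S,5S)-oxolan-3-ol F5, which TESCl and imidazole convert into 13.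

**Step 18.** The allylic aluminium alkoxide may ionise or take up methyl under the Lewis acidic carboalumination conditions, and the alkenylalane may be protonated or transfer methyl instead of the alkenyl group in the coupling. The fallback reverses the polarity of the coupling partners; it sets out from 17 and 22 and comes back at 24. Carboalumination as in step 18 followed by iodinolysis (I2, THF, −30 °C) gives the (1E,4R,5E,9E)-1-iodo-2,6-dimethylundeca-1,5,9-trien-4-ol derivative F7. Zinc insertion into 22 (Zn dust, LiCl, THF) gives the benzylzinc chloride F8. Negishi coupling of F7 with F8 (Pd(OAc)2, SPhos, THF, rt) should give 24.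

**Step 13.** Facial selectivity on the β,β-disubstituted enal may be poor, and the C5' epimers, whose new centre is remote from the oxolane centres, would be hard to separate; transfer of the allenyl instead of the propargyl group is a second risk. The fallback replaces catalyst-controlled addition by kinetic resolution; it sets out from 15 and comes back at 17. Barbier propargylation (propargyl bromide, Zn, THF) gives the C4-epimeric homopropargylic alcohols F6. Sharpless kinetic resolution of this secondary allylic alcohol (Ti(OiPr)4, L-(+)-diisopropyl tartrate, t-BuOOH, 4 Å molecular sieves, CH2Cl2, −20 °C, run past half conversion) is expected to epoxidise the 4S epimer faster, leaving 17, which is separated from the epoxy alcohol by chromatography. The same resolution can also be used to upgrade material from step 13.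

## Further compounds

F1 | step 10 | (2E,6E)-8-[(4-methoxyphenyl)methoxy]-2,6-dimethylocta-2,6-dienal | COc1ccc(COC/C=C(\C)CC/C=C(\C)C=O)cc1
F2 | step 10 | 2-[(2E,6E)-8-[(4-methoxyphenyl)methoxy]-6-methylocta-2,6-dien-2-yl]-5,5-dimethyl-1,3-dioxolan-4-one (racemic, drawn without descriptor) | COc1ccc(COC/C=C(\C)CC/C=C(\C)C2OC(=O)C(C)(C)O2)cc1
F3 | step 10 | 2-[(2E,6E)-8-[(4-methoxyphenyl)methoxy]-6-methylocta-2,6-dien-2-yl]-5,5-dimethyl-4-methylidene-1,3-dioxolane (racemic, drawn without descriptor) | COc1ccc(COC/C=C(\C)CC/C=C(\C)C2OC(=C)C(C)(C)O2)cc1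
F4 | step 10 | cis-5-[(2E,6E)-8-[(4-methoxyphenyl)methoxy]-6-methylocta-2,6-dien-2-yl]-2,2-dimethyloxolan-3-ol (racemate, drawn without descriptors) | COc1ccc(COC/C=C(\C)CC/C=C(\C)C2CC(O)C(C)(C)O2)cc1
F5 | step 10 | (3S,5S)-5-[(2E,6E)-8-[(4-methoxyphenyl)methoxy]-6-methylocta-2,6-dien-2-yl]-2,2-dimethyloxolan-3-ol | COc1ccc(COC/C=C(\C)CC/C=C(\C)[C@@H]2C[C@H](O)C(C)(C)O2)cc1
F6 | step 13 | (5E,9E)-10-{(2S,4S)-5,5-dimethyl-4-[(triethylsilyl)oxy]oxolan-2-yl}-6-methylundeca-5,9-dien-1-yn-4-ol, both C4 epimers | C#CCC(O)/C=C(\C)CC/C=C(\C)[C@@H]1C[C@H](O[Si](CC)(CC)CC)C(C)(C)O1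
F7 | step 18 | (1E,4R,5E,9E)-10-{(2S,4S)-5,5-dimethyl-4-[(triethylsilyl)oxy]oxolan-2-yl}-1-iodo-2,6-dimethylundeca-1,5,9-trien-4-ol | I/C=C(\C)C[C@H](/C=C(\C)CC/C=C(\C)[C@@H]1C[C@H](O[Si](CC)(CC)CC)C(C)(C)O1)O
F8 | step 18 | chlorido({2-[(tert-butyldimethylsilyl)oxy]-5-methoxy-3-methylphenyl}methyl)zinc | COc1cc(C)c(O[Si](C)(C)C(C)(C)C)c(C[Zn]Cl)c1
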